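The synthesis rests on the C5–C6 disconnection of ring B: C6 is traced back to an aldehyde carbon and C5 to the β-carbon of a ring A enone whose carbonyl is the later C3 oxygen. A chiral carbene turns the aldehyde of an achiral 4-methyl-4-(4-oxobutyl)cyclohexa-2,5-dienone into an acyl anion equivalent that attacks one of the two enantiotopic enone arms; this single operation closes ring B and fixes the quaternary C10 together with C5. The precursor carries no further ring substituent, so its mirror plane is intact. Afterwards C5 is inverted, ring A is oxygenated, the C6 carbonyl is transposed to C8 and the C7 side chain is attached by cross-coupling and hydrated last.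

Key step: step 6

Remark on numbering: ring atoms carry eudesmane locants (ring A: C1–C5 and C10; ring B: C5–C10; C14 = methyl on C10, C15 = methyl on C4, C11–C13 = side chain on C7). β is the face of the C10 methyl, α the opposite face.
Remark on the catalyst: both enantiomers of the aminoindanol-derived triazolium salt are available; the one that gives 13 as drawn is used, and the sense of induction is to be confirmed on the first run.
Remark on configuration: cis-diketone 13 already has the C10 configuration of the target; only C5 has to be inverted (step 7).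

Step 1
Reactants: 1 propanal; 2 cyclohexylamine
Product: 3 N-cyclohexylpropan-1-imine
Conditions: neat, 0 °C → rt; K2CO3 (drying); distillation
Reagents that add atoms: none
Why: Condensation of the aldehyde with a primary amine (imine formation) gives the aldimine needed for clean α-monoalkylation of propanal.

Step 2
Reactants: 3 N-cyclohexylpropan-1-imine; 4 5-bromopent-1-ene
Product: 6 2-methylhept-6-enal (racemic), via alkylated imine 5 (not isolated)
Conditions: LiN(iPr)2, THF, 0 °C; 4, 0 °C → rt; then aq. oxalic acid, rt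
Reagents that add atoms: water, O
Why: Metalloenamine alkylation: the lithiated aldimine is alkylated once by the primary bromide and mild acid hydrolysis frees the α-branched aldehyde; the new centre is racemic and later becomes the prochiral C10.

Step 3
Reactants: 6 2-methylhept-6-enal; 7 methyl vinyl ketone
Product: 9 4-methyl-4-(pent-4-en-1-yl)cyclohex-2-en-1-one (racemic), via Michael adduct 8 (not isolated)
Conditions: H2SO4 (cat.), toluene, 45 °C, then reflux (water separator)
Reagents that add atoms: none
Why: Acid-catalysed Robinson annulation of an α-branched aldehyde (Michael addition through the enol, then intramolecular aldol condensation) is a standard entry to 4,4-disubstituted cyclohexenones; the quaternary centre is racemic.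

Step 4
Reactants: 9 4-methyl-4-(pent-4-en-1-yl)cyclohex-2-en-1-one
Product: 10 4-methyl-4-(pent-4-en-1-yl)cyclohexa-2,5-dien-1-one
Conditions: DDQ, 1,4-dioxane, reflux
Reagents that add atoms: none
Why: Quinone dehydrogenation (hydride abstraction from the dienol) of a 4,4-disubstituted cyclohexenone gives the cross-conjugated, achiral dienone; the isolated terminal alkene is inert.

Step 5
Reactants: 10 4-methyl-4-(pent-4-en-1-yl)cyclohexa-2,5-dien-1-one
Product: 12 4-(1-methyl-4-oxocyclohexa-2,5-dien-1-yl)butanal, via ozonide 11 (not isolated)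
Conditions: O3, CH2Cl2, −78 °C (dye end point); then PPh3, −78 °C → rt
Reagents that add atoms: ozone, [O-][O+]=O
Why: Ozonolysis with reductive work-up: the electron-rich monosubstituted alkene reacts far faster than the electron-poor dienone double bonds.

Step 6
Reactants: 12 4-(1-methyl-4-oxocyclohexa-2,5-dien-1-yl)butanal
Product: 13 (4aS,8aR)-4a-methyl-4a,5,6,7-tetrahydronaphthalene-2,8(1H,8aH)-dione (cis-fused, 5β-H)
Conditions: 2-(pentafluorophenyl)-5a,10b-dihydro-4H,6H-indeno[2,1-b][1,2,4]triazolo[4,3-d][1,4]oxazin-2-ium tetrafluoroborate, single enantiomer (10 mol%), KN(SiMe3)2 (10 mol%), toluene, 23 °C, 0.02 M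
Reagents that add atoms: none
Why: The free carbene adds to the aldehyde carbon C6 and proton transfer gives the enaminol (acyl anion equivalent), which adds in a conjugate sense to C5 of one enone arm; protonation at C4 and loss of the carbene release the 1,4-diketone. The closest known reaction type is the carbene-catalysed enantioselective intramolecular Stetter desymmetrisation of 4,4-disubstituted cyclohexa-2,5-dienones that carry a tethered aldehyde. Ring B closes in the 6-exo-trig mode (C5–C6 bond formed, C4 stays outside the new ring). C10 becomes stereogenic because only one of the two enantiotopic arms reacts, a choice made by the chiral carbene; C5 is set by the tether, which reaches only the dienone face it is attached to, so H5 ends up cis to the C10 methyl. The step needs discrimination of the enantiotopic arms, secured by the mirror symmetry of 12 together with the catalyst, and preference for the Stetter pathway over aldol or benzoin reactions, secured by intramolecularity, the quaternary C10 in the tether, catalytic base and dilution.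

Step 7
Reactants: 13 cis-fused diketone
Product: 14 (4aS,8aS)-4a-methyl-4a,5,6,7-tetrahydronaphthalene-2,8(1H,8aH)-dione (trans-fused, 5α-H)
Conditions: DBU (0.2 equiv), CH2Cl2, rt; chromatography, recovered 13 resubmitted
Reagents that add atoms: none
Why: Thermodynamic epimerisation through the C6 enolate equilibrates C5; the trans-fused diketone, with both ring bonds at C5 equatorial, should be the major component and is separated while the cis isomer is recycled.

Step 8
Reactants: 14 trans-fused diketone
Product: 15 6β-hydroxy-11,12,13,15-tetranor-5α-eudesm-1-en-3-one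
Conditions: NaBH4 (0.3 equiv), MeOH/CH2Cl2, −78 → −40 °C
Reagents that add atoms: none
Why: Chemoselective borohydride reduction: a saturated ketone is reduced faster than a conjugated enone, and hydride attack anti to the axial C10 methyl should give the 6β alcohol, which masks C6 and locks C5 (the C6 centre is temporary).

Step 9
Reactants: 15 hydroxy enone
Product: 16 6β-hydroxy-11,12,13-trinor-5α-eudesm-1-en-3-one (4α-methyl epimer drawn)
Conditions: LiN(iPr)2 (2.2 equiv), THF, −78 °C; MeI (1.2 equiv), −78 → −40 °C
Reagents that add atoms: iodomethane, CI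
Why: Enolate alkylation: the enone can be deprotonated only at C4 (C10 is quaternary), the hindered alkoxide is a spectator, and the cross-conjugated dienolate is C-methylated; the C4 configuration is erased in step 10.

Step 10
Reactants: 16 4-methyl hydroxy enone
Product: 17 4α,6β-dihydroxy-11,12,13-trinor-5α-eudesm-1-en-3-one (4β-methyl)
Conditions: KN(SiMe3)2 (2.5 equiv), THF, −78 °C; 2-(phenylsulfonyl)-3-phenyloxaziridine, −78 °C
Reagents that add atoms: 2-(phenylsulfonyl)-3-phenyloxaziridine, O=S(=O)(N1OC1c1ccccc1)c1ccccc1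
Why: Enolate hydroxylation with an N-sulfonyloxaziridine: the potassium dienolate is attacked from the α face, opposite the axial C10 methyl and the 6β oxygen, which sets the 4α-hydroxy-4β-methyl centre.

Step 11
Reactants: 17 α′-hydroxy enone
Product: 18 4α,6β-dihydroxy-11,12,13-trinor-5α-eudesman-3-one
Conditions: H2 (1 atm), Pd/C, EtOAc, rt
Reagents that add atoms: none
Why: Heterogeneous catalytic hydrogenation saturates the disubstituted C1=C2 bond, which had served to block enolisation towards C2; no stereocentre is formed.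

Step 12
Reactants: 18 saturated hydroxy ketone
Product: 19 11,12,13-trinor-5α-eudesmane-3α,4α,6β-triol
Conditions: LiBH(sBu)3 (4 equiv), THF, −78 → −20 °C; aqueous work-up
Reagents that add atoms: none
Why: Reduction with a bulky trialkylborohydride: attack along the equatorial trajectory gives the axial 3α alcohol, cis to the 4α hydroxyl, as in reductions of 4,4-disubstituted 3-oxo terpenoids.

Step 13
Reactants: 19 triol
Product: 20 3α,4α-(isopropylidenedioxy)-11,12,13-trinor-5α-eudesman-6β-ol
Conditions: 2,2-dimethoxypropane, pyridinium p-toluenesulfonate (cat.), acetone, rt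
Reagents that add atoms: 2,2-dimethoxypropane, COC(C)(C)OC
Why: Acid-catalysed acetonide formation engages only the cis vicinal diol; the 6β hydroxyl is anti to O4 and stays free.

Step 14
Reactants: 20 acetonide alcohol
Product: 21 3α,4α-(isopropylidenedioxy)-11,12,13-trinor-5α-eudesman-6-one
Conditions: 1,1,1-triacetoxy-1,1-dihydro-1,2-benziodoxol-3(1H)-one (DMP), NaHCO3, CH2Cl2, rt
Reagents that add atoms: none
Why: Dess–Martin oxidation of the hindered axial secondary alcohol regenerates the C6 ketone under buffered conditions; enolisation towards C5 is disfavoured by allylic strain with the fully substituted C4, so C5 stays fixed from here on.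

Step 15
Reactants: 21 C6 ketone
Product: 23 3α,4α-(isopropylidenedioxy)-11,12,13-trinor-5α-eudesm-7-en-6-one, via silyl enol ether 22 (not isolated)
Conditions: LiN(iPr)2, Me3SiCl, THF, −78 °C; then Pd(OAc)2 (1.1 equiv), MeCN, rt
Reagents that add atoms: chlorotrimethylsilane, C[Si](C)(C)Cl (its silyl group is present only in 22)
Why: Saegusa–Ito oxidation: kinetic enolisation towards the C7 methylene (C5–H is a hindered methine) and silylation, then palladation and β-hydride elimination, give the C7=C8 enone.

Step 16
Reactants: 23 enone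
Product: 24 7α,8α-epoxy-3α,4α-(isopropylidenedioxy)-11,12,13-trinor-5α-eudesman-6-one
Conditions: 30% H2O2, NaOH (cat.), MeOH, 0 °C
Reagents that add atoms: hydrogen peroxide, OO
Why: Weitz–Scheffer nucleophilic epoxidation: hydroperoxide adds to the unhindered C8, expected from the face opposite the C10 methyl, and the enolate closes the epoxide; either epoxide serves because these centres are lost later.

Step 17
Reactants: 24 epoxy ketone
Product: 26 3α,4α-(isopropylidenedioxy)-11,12,13-trinor-5α-eudesm-6-en-8α-ol, via epoxy hydrazone 25 (not isolated)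
Conditions: N2H4·H2O, AcOH (cat.), MeOH, 0 °C → rt
Reagents that add atoms: hydrazine, NN (its nitrogen atoms are present only in 25)
Why: Wharton transposition: the epoxy hydrazone fragments with loss of dinitrogen to the allylic alcohol, which moves the oxygen from C6 to C8 and creates C6=C7; C8 keeps the epoxide configuration and C5 is not touched.

Step 18
Reactants: 26 allylic alcohol
Product: 27 3α,4α-(isopropylidenedioxy)-11,12,13-trinor-5α-eudesm-6-en-8-one
Conditions: DMP, NaHCO3, CH2Cl2, rt
Reagents that add atoms: none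
Why: Dess–Martin oxidation of the secondary allylic alcohol gives the C6=C7–C8=O enone of the target.

Step 19
Reactants: 27 enone
Product: 28 7-iodo-3α,4α-(isopropylidenedioxy)-11,12,13-trinor-5α-eudesm-6-en-8-one
Conditions: I2, pyridine/CH2Cl2, 0 °C → rt
Reagents that add atoms: iodine, II
Why: α-Iodination of an enone by the iodine–pyridine method (reversible conjugate addition of pyridine, iodination of the enolate, elimination) places the halogen on C7 without leaving a substituent on the hindered C6.

Step 20
Reactants: 28 iodo enone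
Product: 29 3α,4α-(isopropylidenedioxy)-5α-eudesma-6,11-dien-8-one
Conditions: Pd2(dba)3 (cat.), AsPh3, CuI, tributyl(prop-1-en-2-yl)stannane, N-methylpyrrolidone, rt → 50 °C
Reagents that add atoms: tributyl(prop-1-en-2-yl)stannane, C=C(C)[Sn](CCCC)(CCCC)CCCC
Why: Stille coupling of the α-iodo enone (oxidative addition, copper-assisted transmetallation, reductive elimination) forms the C7–C11 bond under neutral conditions.

Step 21
Reactants: 29 dienone acetonide
Product: 30 3α,4α-dihydroxy-5α-eudesma-6,11-dien-8-one
Conditions: AcOH/H2O (4:1), 45 °C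
Reagents that add atoms: none
Why: Acid-catalysed acetal hydrolysis frees the cis diol; the dienone has no acid-labile group.

Step 22
Reactants: 30 diol; 31 angelic acid
Product: 32 3α-angeloyloxy-4α-hydroxy-5α-eudesma-6,11-dien-8-one
Conditions: 31, 2,4,6-trichlorobenzoyl chloride, Et3N, toluene, rt; then 30, 70 °C
Reagents that add atoms: none
Why: Yamaguchi esterification with the preformed mixed anhydride and no nucleophilic catalyst acylates the secondary 3α hydroxyl (the tertiary one is inert) and avoids isomerisation of the angelate to the tiglate.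

Step 23
Reactants: 32 hydroxy angelate
Product: 33 4α-acetoxy-3α-angeloyloxy-5α-eudesma-6,11-dien-8-one
Conditions: Ac2O, Et3N, 4-(dimethylamino)pyridine, CH2Cl2, rt → 40 °C
Reagents that add atoms: acetic anhydride, CC(=O)OC(C)=O
Why: Nucleophile-catalysed acetylation of the only free hydroxyl, the tertiary 4α-OH; it is done before the second tertiary alcohol exists, so no differentiation is needed.

Step 24
Reactants: 33 dienone diester
Product: 35 4α-acetoxy-3α-angeloyloxy-11-hydroxy-5α-eudesm-6-en-8-one (target), via hydroperoxide 34 (not isolated)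
Conditions: Co(acac)2 (20 mol%), PhSiH3, O2 (1 atm), i-PrOH/THF, 0 °C → rt; then PPh3
Reagents that add atoms: dioxygen, O=O
Why: Mukaiyama hydration: cobalt hydride transfers a hydrogen atom to the terminal CH2 of the 1,1-disubstituted alkene, the tertiary allylic radical is trapped by O2 at the accessible C11 (C6 is shielded), and reduction of the peroxide gives the tertiary alcohol; the angelate and enone double bonds are poorer hydrogen-atom acceptors.

Compound list
1 | propanal | CCC=O | starting material
2 | cyclohexylamine | NC1CCCCC1 | starting material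
3 | N-cyclohexylpropan-1-imine | CCC=NC1CCCCC1 | intermediate
4 | 5-bromopent-1-ene | C=CCCCBr | starting material
5 | N-cyclohexyl-2-methylhept-6-en-1-imine (racemic, not isolated) | C=CCCCC(C)C=NC1CCCCC1 | intermediate
6 | 2-methylhept-6-enal (racemic) | C=CCCCC(C)C=O | intermediate
7 | methyl vinyl ketone (but-3-en-2-one) | CC(=O)C=C | starting material
8 | 2-methyl-2-(3-oxobutyl)hept-6-enal (racemic, not isolated) | C=CCCCC(C)(CCC(C)=O)C=O | intermediate
9 | 4-methyl-4-(pent-4-en-1-yl)cyclohex-2-en-1-one (racemic) | C=CCCCC1(C)CCC(=O)C=C1 | intermediate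
10 | 4-methyl-4-(pent-4-en-1-yl)cyclohexa-2,5-dien-1-one | C=CCCCC1(C)C=CC(=O)C=C1 | intermediate
11 | 3-[3-(1-methyl-4-oxocyclohexa-2,5-dien-1-yl)propyl]-1,2,4-trioxolane (not isolated) | CC1(CCCC2OCOO2)C=CC(=O)C=C1 | intermediate
12 | 4-(1-methyl-4-oxocyclohexa-2,5-dien-1-yl)butanal | CC1(CCCC=O)C=CC(=O)C=C1 | intermediate
13 | (4aS,8aR)-4a-methyl-4a,5,6,7-tetrahydronaphthalene-2,8(1H,8aH)-dione (cis-fused, 5β-H) | O=C1C=C[C@]2(C)CCCC(=O)[C@@H]2C1 | intermediate
14 | (4aS,8aS)-4a-methyl-4a,5,6,7-tetrahydronaphthalene-2,8(1H,8aH)-dione (trans-fused, 5α-H) | O=C1C=C[C@]2(C)CCCC(=O)[C@H]2C1 | intermediate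
15 | 6β-hydroxy-11,12,13,15-tetranor-5α-eudesm-1-en-3-one | O=C1C=C[C@]2(C)CCC[C@@H](O)[C@H]2C1 | intermediate
16 | 6β-hydroxy-11,12,13-trinor-5α-eudesm-1-en-3-one (4α-methyl epimer) | O=C1C=C[C@]2(C)CCC[C@@H](O)[C@H]2[C@@H]1C | intermediate
17 | 4α,6β-dihydroxy-11,12,13-trinor-5α-eudesm-1-en-3-one | O=C1C=C[C@]2(C)CCC[C@@H](O)[C@H]2[C@]1(C)O | intermediate
18 | 4α,6β-dihydroxy-11,12,13-trinor-5α-eudesman-3-one | O=C1CC[C@]2(C)CCC[C@@H](O)[C@H]2[C@]1(C)O | intermediate
19 | 11,12,13-trinor-5α-eudesmane-3α,4α,6β-triol | O[C@@H]1CC[C@]2(C)CCC[C@@H](O)[C@H]2[C@]1(C)O | intermediate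
20 | 3α,4α-(isopropylidenedioxy)-11,12,13-trinor-5α-eudesman-6β-ol | CC1(C)O[C@@H]2CC[C@]3(C)CCC[C@@H](O)[C@H]3[C@]2(C)O1 | intermediate
21 | 3α,4α-(isopropylidenedioxy)-11,12,13-trinor-5α-eudesman-6-one | CC1(C)O[C@@H]2CC[C@]3(C)CCCC(=O)[C@H]3[C@]2(C)O1 | intermediate
22 | 6-(trimethylsilyloxy)-3α,4α-(isopropylidenedioxy)-11,12,13-trinor-5α-eudesm-6-ene (not isolated) | CC1(C)O[C@@H]2CC[C@]3(C)CCC=C(O[Si](C)(C)C)[C@H]3[C@]2(C)O1 | intermediate
23 | 3α,4α-(isopropylidenedioxy)-11,12,13-trinor-5α-eudesm-7-en-6-one | CC1(C)O[C@@H]2CC[C@]3(C)CC=CC(=O)[C@H]3[C@]2(C)O1 | intermediate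
24 | 7α,8α-epoxy-3α,4α-(isopropylidenedioxy)-11,12,13-trinor-5α-eudesman-6-one | CC1(C)O[C@@H]2CC[C@]3(C)C[C@@H]4O[C@@H]4C(=O)[C@H]3[C@]2(C)O1 | intermediate
25 | C6 hydrazone of 24 (not isolated) | CC1(C)O[C@@H]2CC[C@]3(C)C[C@@H]4O[C@@H]4C(=NN)[C@H]3[C@]2(C)O1 | intermediate
26 | 3α,4α-(isopropylidenedioxy)-11,12,13-trinor-5α-eudesm-6-en-8α-ol | CC1(C)O[C@@H]2CC[C@]3(C)C[C@H](O)C=C[C@H]3[C@]2(C)O1 | intermediate
27 | 3α,4α-(isopropylidenedioxy)-11,12,13-trinor-5α-eudesm-6-en-8-one | CC1(C)O[C@@H]2CC[C@]3(C)CC(=O)C=C[C@H]3[C@]2(C)O1 | intermediate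
28 | 7-iodo-3α,4α-(isopropylidenedioxy)-11,12,13-trinor-5α-eudesm-6-en-8-one | CC1(C)O[C@@H]2CC[C@]3(C)CC(=O)C(I)=C[C@H]3[C@]2(C)O1 | intermediate
29 | 3α,4α-(isopropylidenedioxy)-5α-eudesma-6,11-dien-8-one | CC1(C)O[C@@H]2CC[C@]3(C)CC(=O)C(C(C)=C)=C[C@H]3[C@]2(C)O1 | intermediate
30 | 3α,4α-dihydroxy-5α-eudesma-6,11-dien-8-one | O[C@@H]1CC[C@]2(C)CC(=O)C(C(C)=C)=C[C@H]2[C@]1(C)O | intermediate
31 | angelic acid ((Z)-2-methylbut-2-enoic acid) | C/C=C(/C)C(=O)O | starting material
32 | 3α-angeloyloxy-4α-hydroxy-5α-eudesma-6,11-dien-8-one | C/C=C(/C)C(=O)O[C@@H]1CC[C@]2(C)CC(=O)C(C(C)=C)=C[C@H]2[C@]1(C)O | intermediate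
33 | 4α-acetoxy-3α-angeloyloxy-5α-eudesma-6,11-dien-8-one | C/C=C(/C)C(=O)O[C@@H]1CC[C@]2(C)CC(=O)C(C(C)=C)=C[C@H]2[C@]1(C)OC(C)=O | intermediate
34 | 4α-acetoxy-3α-angeloyloxy-11-hydroperoxy-5α-eudesm-6-en-8-one (not isolated) | C/C=C(/C)C(=O)O[C@@H]1CC[C@]2(C)CC(=O)C(C(C)(C)OO)=C[C@H]2[C@]1(C)OC(C)=O | intermediate
35 | 4α-acetoxy-3α-angeloyloxy-11-hydroxy-5α-eudesm-6-en-8-one (CNP0351454.1) | C/C=C(/C)C(=O)O[C@@H]1CC[C@]2(C)CC(=O)C(C(C)(C)O)=C[C@H]2[C@]1(C)OC(C)=O | target

Total step count: 24. Longest linear sequence: 24 steps (from propanal 1; the route is fully linear, angelic acid 31 is bought).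

Steps most likely to fail

Step 6. The closure of a six-membered ring from an enolisable aliphatic aldehyde may be slower than base-induced aldol-type condensation or Michael addition of the aldehyde enolate, and the carbene may discriminate the two enone arms poorly. The fallback sets out from 12 and comes back at 13; it replaces the acyl anion equivalent by a nitronate. Aldehyde 12 is condensed with NH2OH·HCl/NaOAc to 4-(1-methyl-4-oxocyclohexa-2,5-dien-1-yl)butanal oxime F1, which is oxidised (NaBO3·4H2O, AcOH) to 4-methyl-4-(4-nitrobutyl)cyclohexa-2,5-dien-1-one F2. A bifunctional cinchona-alkaloid thiourea then effects the desymmetrising intramolecular nitro-Michael addition to the cis-fused nitro enone F3. A Nef reaction (NaOMe, MeOH; then buffered TiCl3) turns the secondary nitro group into the C6 ketone of 13.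

Step 7. The equilibrium may lie insufficiently on the trans side, because the angular methyl brings cis- and trans-fused 6-ketones close in energy, and long exposure to base invites aldol-type side reactions. The fallback sets out from 13 and comes back at 14; it fixes C5 under kinetic control. Diketone 13 is dehydrogenated (DDQ, 1,4-dioxane, 80 °C) to the ene-dione (4aS)-4a-methyl-4a,5,6,7-tetrahydronaphthalene-2,8-dione F4, whose C4=C5 bond is reduced with Zn in AcOH. Ketonisation of the resulting enol by protonation of C5 from the open α face, anti to the C10 methyl (ring A is flat at this stage), should give 14.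

Step 24. Hydrogen-atom transfer may go to the enone or angelate double bond, or the allylic radical may be oxygenated at C6, which would give reduced or regioisomeric products on the last intermediate. The fallback sets out from 28 and comes back at 35; it makes the carbinol by carbonyl addition and protects it. Luche reduction of 28 (NaBH4, CeCl3·7H2O, MeOH) gives the 7-iodo allylic alcohol F5. Iodine–lithium exchange (t-BuLi, THF, −78 °C) and addition to acetone give the 8,11-diol F6, and MnO2 oxidises the secondary allylic alcohol to the 11-hydroxy enone acetonide F7. Silylation (tert-butyldimethylsilyl triflate, 2,6-lutidine) gives the tertiary silyl ether F8, and aqueous AcOH removes the acetonide to give the diol F9. Esterification as in step 22 gives the angelate F10 and acetylation as in step 23 gives the angelate acetate F11, in which the acetylated oxygen is the only free hydroxyl. HF·pyridine then frees the C11 hydroxyl to give 35.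

Further compounds
F1 | step 6 | 4-(1-methyl-4-oxocyclohexa-2,5-dien-1-yl)butanal oxime | CC1(CCCC=NO)C=CC(=O)C=C1
F2 | step 6 | 4-methyl-4-(4-nitrobutyl)cyclohexa-2,5-dien-1-one | CC1(CCCC[N+](=O)[O-])C=CC(=O)C=C1
F3 | step 6 | 6-nitro-11,12,13,15-tetranor-5β-eudesm-1-en-3-one (cis-fused, C6 epimers) | O=C1C=C[C@]2(C)CCCC([N+](=O)[O-])[C@@H]2C1
F4 | step 7 | (4aS)-4a-methyl-4a,5,6,7-tetrahydronaphthalene-2,8-dione | O=C1C=C[C@]2(C)CCCC(=O)C2=C1
F5 | step 24 | 7-iodo-3α,4α-(isopropylidenedioxy)-11,12,13-trinor-5α-eudesm-6-en-8-ol | CC1(C)O[C@@H]2CC[C@]3(C)CC(O)C(I)=C[C@H]3[C@]2(C)O1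
F6 | step 24 | 3α,4α-(isopropylidenedioxy)-5α-eudesm-6-ene-8,11-diol | CC1(C)O[C@@H]2CC[C@]3(C)CC(O)C(C(C)(C)O)=C[C@H]3[C@]2(C)O1
F7 | step 24 | 11-hydroxy-3α,4α-(isopropylidenedioxy)-5α-eudesm-6-en-8-one | CC1(C)O[C@@H]2CC[C@]3(C)CC(=O)C(C(C)(C)O)=C[C@H]3[C@]2(C)O1
F8 | step 24 | 11-(tert-butyldimethylsilyloxy)-3α,4α-(isopropylidenedioxy)-5α-eudesm-6-en-8-one | CC1(C)O[C@@H]2CC[C@]3(C)CC(=O)C(C(C)(C)O[Si](C)(C)C(C)(C)C)=C[C@H]3[C@]2(C)O1
F9 | step 24 | 11-(tert-butyldimethylsilyloxy)-3α,4α-dihydroxy-5α-eudesm-6-en-8-one | O[C@@H]1CC[C@]2(C)CC(=O)C(C(C)(C)O[Si](C)(C)C(C)(C)C)=C[C@H]2[C@]1(C)O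
F10 | step 24 | 3α-angeloyloxy-11-(tert-butyldimethylsilyloxy)-4α-hydroxy-5α-eudesm-6-en-8-one | C/C=C(/C)C(=O)O[C@@H]1CC[C@]2(C)CC(=O)C(C(C)(C)O[Si](C)(C)C(C)(C)C)=C[C@H]2[C@]1(C)O
F11 | step 24 | 4α-acetoxy-3α-angeloyloxy-11-(tert-butyldimethylsilyloxy)-5α-eudesm-6-en-8-one | C/C=C(/C)C(=O)O[C@@H]1CC[C@]2(C)CC(=O)C(C(C)(C)O[Si](C)(C)C(C)(C)C)=C[C@H]2[C@]1(C)OC(C)=O
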